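# Gentiside F by anodic Kolbe cross-coupling of a chiral-pool acid with a diacid half-ester

Numbering used throughout: 1 (S)-2-methylbutan-1-ol, 2 (S)-1-bromo-2-methylbutane, 3 diethyl malonate, 4 alkylated malonate, 5 its diacid, 6 (S)-4-methylhexanoic acid, 7 tetradecanedioic acid, 8 its dimethyl ester, 9 barium salt of the half-ester, 10 the half-ester, 11 methyl (16S)-16-methyloctadecanoate, 12 (16S)-16-methyloctadecan-1-ol, 13 2,3-dihydroxybenzoic acid, 14 its tribenzyl derivative, 15 2,3-bis(benzyloxy)benzoic acid, 16 the protected ester, 17 Gentiside F. Chain carbons are numbered C1 (oxygen-bearing) to C18.

## Analysis of the target

Gentiside F (17) is the ester of 2,3-dihydroxybenzoic acid (13) with (16S)-16-methyloctadecan-1-ol (12); its only ring is the benzene ring, which carries the carboxyl group at its C1 and hydroxyl groups at C2 and C3. In the alkyl chain, C1 to C15 are fifteen unbranched methylene groups, C16 is a methine bearing a methyl branch, and C17–C18 form the ethyl end (an anteiso chain). C16 is the single stereocentre; its substituents rank C15 chain > ethyl > methyl > H, and the SMILES corresponds to S. It lies fifteen carbons from the nearest heteroatom and its three carbon substituents differ only in length, so no neighbouring group can direct its formation, and once it is part of the chain its configuration can hardly be measured or upgraded. The sensitive groups are the free catechol (air oxidation, chelation, competing O-acylation) and the aryl ester, which tolerates neither hydride nor hydroxide and therefore has to be made late. The difficulty is thus one of economy: a small chiral fragment has to be joined to a long inert chain without a trail of activating groups to remove and without any risk to C16. The plan rests on the unbroken methylene run C1–C15 beside the remote C16 methine: the C13–C14 bond inside this run is made by coupling two primary alkyl radicals released from carboxylic acids, so that C16 comes ready-made from the chiral pool and only gas is lost at the junction.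

## Retrosynthetic reasoning

**Ester and catechol.** The last skeletal connection is the acyl C–O bond between the C1 oxygen of the chain and the carboxyl carbon of the aromatic ring. Cutting it gives alcohol 12 and the aromatic acid. A free catechol would compete as a nucleophile and oxidise, so the acid is used as its bis(benzyl ether) 15. The coupled ester 16 is unmasked to 17 by hydrogenolysis, which leaves an alkyl benzoate untouched. Acid 15 comes from 13 by exhaustive benzylation to 14 and hydrolysis of the benzyl ester.

**C1 oxidation level.** Alcohol 12 is traced to the methyl ester 11. An ester is chosen at C1 because it survives an anodic coupling unchanged and can be carried by one of the radical partners. The forward step is a plain hydride reduction, run before the aryl ester exists.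

**Key disconnection, C13–C14.** In 11 the carbons C2–C15 are all methylene groups, so no bond there has a polar handle. The C13–C14 bond is cut homolytically and each radical is written as the carboxylic acid one carbon longer, which gives 6 and 10. The cut is placed here for three reasons:
- The C16 centre stays inside the small fragment, two bonds from the reacting carbon.
- The large fragment is a derivative of the even-numbered C14 diacid 7, a commodity. A cut one bond nearer to C16 would call for a less available odd-numbered diacid, and a cut one bond further away would need a three-carbon instead of a two-carbon extension of the chiral unit.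
- Acid 6 is exactly two carbons longer than the chiral-pool alcohol 1.

The gain is that both carboxyl carbons leave as gas, so nothing has to be removed from the junction afterwards. The forward reaction has to favour the unsymmetrical coupling over the two symmetrical ones and keep the radicals from being oxidised further to cations.

**Chiral acid 6.** Acid 6 is disconnected at its C2–C3 bond (C14–C15 of the target) into electrophile 2 and the two-carbon nucleophile 3. Alkylation gives 4; hydrolysis to 5 and loss of one carboxyl group gives 6. Bromide 2 comes from 1 by substitution of the hydroxyl group under conditions that avoid carbocations. No bond to the stereocentre is made or broken at any stage.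

**Half-ester 10.** Half-ester 10 arises by differentiating the two identical ends of 7: both carboxyl groups are esterified to 8 and one ester is hydrolysed, the half-ester salt 9 leaving the solution as it forms.

## Alternatives that were turned down

Alternative 1: Lithiation–borylation at C16.
- Disconnection: C15–C16, with C16 created as a secondary boronic ester.
- Forward key step: ethyl 2,4,6-triisopropylbenzoate A3 is deprotonated next to oxygen by a sec-alkyllithium in the presence of a chiral diamine. The configurationally defined carbenoid adds to the primary pinacol boronic ester A2 (the C1–C15 chain with a silyl ether at C1). 1,2-Migration of the chain from boron to carbon with loss of the benzoate gives the secondary boronic ester A1.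
- For: the step is reagent-controlled and stereospecific, it can deliver either enantiomer, and it joins two components without statistical by-products. On the cleanness of the coupling it is stronger than the chosen step.
- Against: C16 in A1 still carries boron where the ethyl group belongs, so a Zweifel vinylation and a hydrogenation must follow. A2 needs an ω-functionalised C15 chain, a borylation and a silyl group that is later removed. The step uses a stoichiometric chiral diamine and cryogenic organolithium chemistry. The enantiomeric purity is what the reagent delivers and cannot be raised later on an oil with a remote methyl branch.
- Comparison: it is clearly longer (chain preparation, protection and two post-coupling steps). The chosen route accepts a statistical coupling and offers in exchange a stereocentre taken from the chiral pool and no protecting group on the chain.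

Alternative 2: Johnson–Claisen relay of a carbinol configuration.
- Disconnection: C16–C17, with the stereocentre transferred from a C14 carbinol.
- Forward key step: the (S,E)-allylic alcohol A5 is heated with triethyl orthoacetate A6 and a weak acid catalyst. The ketene acetal rearranges through a chair transition state with the long chain equatorial. The C16–C17 bond forms, the C14–O bond breaks and an E double bond appears at C14–C15, giving ester A4.
- For: chirality transfer in this rearrangement is dependable, the reaction needs no metal and scales well, and the union itself is high-yielding and non-statistical, which the Kolbe step is not.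
- Against: the configuration must first be created at a carbinol (asymmetric reduction or resolution), so it is not taken from the pool. A4 is over-functionalised for this target. The ester carbon must be taken down to the C18 methyl group (reduction, sulfonylation, hydride displacement), the C14=C15 alkene must be saturated and the benzyl ether removed.
- Comparison: it needs roughly twice as many operations, most of them redox corrections at carbons that end up as plain CH2 or CH3. The chosen route has no such corrections, because its only auxiliary atoms leave as gas.

Alternative 3: Copper-catalysed asymmetric allylic methylation.
- Disconnection: the C16–CH3 bond.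
- Forward key step: methylmagnesium bromide A9, under a copper catalyst bearing a chiral ferrocenyl diphosphine at low temperature, attacks the γ-carbon of the linear E allylic bromide A8. The double bond transposes to C17–C18 and the branched terminal alkene A7 results.
- For: the chiral information is catalytic, the methyl group is the cheapest nucleophile, and the vinyl group of A7 could be saturated in the same hydrogenation that removes the benzyl ethers at the end. In atom economy of the bond-forming event it beats the chosen step.
- Against: A8 is a C18 chain functionalised at both ends and takes several steps to build. Any unbranched SN2 isomer and any minor enantiomer would end as compounds almost inseparable from 17. Enantioselectivity for purely aliphatic allylic bromides is high but not complete, and it cannot be corrected downstream. A silyl group has to be put on and taken off.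
- Comparison: the step count is similar or higher, with a residual uncertainty in optical purity that the chiral-pool approach does not have. The Kolbe by-products differ from the product by six and eight carbons and are easily removed.

Key step: step 6

Assumption: commercial (S)-2-methylbutan-1-ol of high enantiomeric purity is the source of C16; since no later step makes or breaks a bond at that carbon, the configurational purity of 17 is taken to equal that of 1.

## Route

Step 1
Reactants: 1 (S)-2-methylbutan-1-ol
Product: 2 (S)-1-bromo-2-methylbutane
Conditions: PPh3, Br2, CH2Cl2, 0 °C to rt; distillation
Reagents that add atoms: bromine, BrBr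
Why: Appel-type bromination through the alkoxyphosphonium bromide, with SN2 displacement at the primary carbon so that no cation and no hydride shift arise. The adjacent stereocentre is not a reacting centre and keeps its configuration.

Step 2
Reactants: 2 (S)-1-bromo-2-methylbutane; 3 diethyl malonate
Product: 4 diethyl 2-[(2S)-2-methylbutyl]propanedioate
Conditions: NaOEt, EtOH, NaI (cat.), reflux; 3 in excess
Reagents that add atoms: none
Why: Malonic ester alkylation (SN2) forms the C14–C15 bond; an excess of 3 suppresses dialkylation and catalytic iodide speeds substitution at the β-branched primary carbon. The stereocentre bears no acidic hydrogen and is untouched by ethoxide.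

Step 3
Reactants: 4 diethyl 2-[(2S)-2-methylbutyl]propanedioate
Product: 6 (S)-4-methylhexanoic acid, via 2-[(2S)-2-methylbutyl]propanedioic acid 5 (not isolated)
Conditions: KOH, H2O/EtOH, reflux; then aq. H2SO4, reflux; distillation
Reagents that add atoms: potassium hydroxide, [K+].[OH-]
Why: Saponification followed by decarboxylation of the malonic acid through the cyclic six-membered transition state, the second half of the malonic ester synthesis. C4 of 6 is γ to the carboxyl group and not enolisable, so the configuration is retained.

Step 4
Reactants: 7 tetradecanedioic acid
Product: 8 dimethyl tetradecanedioate
Conditions: MeOH, H2SO4 (cat.), reflux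
Reagents that add atoms: methanol, CO
Why: Fischer esterification driven to completion by methanol as solvent.

Step 5
Reactants: 8 dimethyl tetradecanedioate
Product: 10 14-methoxy-14-oxotetradecanoic acid, via barium 14-methoxy-14-oxotetradecanoate 9 (not isolated)
Conditions: Ba(OH)2·8H2O (0.5 equiv), MeOH, rt; then 2 M HCl, Et2O
Reagents that add atoms: barium hydroxide, [Ba+2].[OH-].[OH-]
Why: Partial saponification of a symmetrical diester; the barium salt of the half-ester is insoluble in methanol and precipitates, which removes it from further hydrolysis. Acidifying the crude precipitate frees 10, and unreacted 8 is recovered from the filtrate.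

Step 6
Reactants: 6 (S)-4-methylhexanoic acid; 10 14-methoxy-14-oxotetradecanoic acid
Product: 11 methyl (16S)-16-methyloctadecanoate
Conditions: smooth Pt anode and Pt cathode, undivided cell, MeOH, NaOMe (ca. 5 mol% of total acid), 10 (3 equiv), constant current ca. 0.25 A cm−2, 45–50 °C, until slightly basic
Reagents that add atoms: none
Why: This is a mixed Kolbe electrolysis, the classical anodic decarboxylative cross-coupling of an alkanoic acid with a dicarboxylic acid half-ester. Each carboxylate is discharged at the platinum anode to an acyloxy radical that loses CO2 at once, giving the primary 3-methylpentyl radical from 6 and the primary 13-methoxy-13-oxotridecyl radical from 10, while protons are reduced to H2 at the cathode and methoxide is regenerated. At high current density on smooth platinum in weakly acidic methanol the radicals are produced in a dense layer at the electrode and should combine faster than they are oxidised further, so the C13–C14 bond forms by radical–radical coupling; both radicals are primary and unstabilised, the case least prone to cation-derived ether and alkene by-products. No ring is closed and no stereocentre is created. C16 lies two bonds from the radical carbon C14, carries no activating group and cannot be reached by an intramolecular hydrogen shift through a feasible ring size, so its configuration is carried through. The selectivity required is cross- over homo-coupling, which for two equally reactive primary radicals is statistical; the threefold excess of cheap 10 should channel most of the valuable 6 into 11. The two symmetrical by-products, a volatile C12 hydrocarbon and a crystalline C28 diester, differ from 11 by eight and six carbons and should be removed by evaporation, crystallisation from cold methanol and distillation or chromatography.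

Step 7
Reactants: 11 methyl (16S)-16-methyloctadecanoate
Product: 12 (16S)-16-methyloctadecan-1-ol
Conditions: LiAlH4, THF, 0 °C to rt; aqueous work-up
Reagents that add atoms: none
Why: Hydride reduction of an unhindered ester to the primary alcohol; the molecule contains no other reducible group.

Step 8
Reactants: 13 2,3-dihydroxybenzoic acid
Product: 14 benzyl 2,3-bis(benzyloxy)benzoate
Conditions: BnBr (3.5 equiv), K2CO3, DMF, 60 °C
Reagents that add atoms: benzyl bromide, BrCc1ccccc1
Why: Williamson O-alkylation of both phenoxides and of the carboxylate in one operation; excess reagent and heat compensate for the hydrogen-bonded C2 hydroxyl.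

Step 9
Reactants: 14 benzyl 2,3-bis(benzyloxy)benzoate
Product: 15 2,3-bis(benzyloxy)benzoic acid
Conditions: NaOH, MeOH/THF/H2O, reflux; then aq. HCl
Reagents that add atoms: sodium hydroxide, [Na+].[OH-]
Why: Saponification cleaves only the benzyl ester; benzyl aryl ethers are inert to hydroxide.

Step 10
Reactants: 12 (16S)-16-methyloctadecan-1-ol; 15 2,3-bis(benzyloxy)benzoic acid
Product: 16 (16S)-16-methyloctadecyl 2,3-bis(benzyloxy)benzoate
Conditions: DCC, DMAP (cat.), CH2Cl2, 0 °C to rt
Reagents that add atoms: none
Why: Steglich esterification; the O-acylisourea is intercepted by DMAP and the acylpyridinium ion acylates the unhindered primary alcohol. With both phenols masked, only the desired ester can form.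

Step 11
Reactants: 16 (16S)-16-methyloctadecyl 2,3-bis(benzyloxy)benzoate
Product: 17 Gentiside F, (16S)-16-methyloctadecyl 2,3-dihydroxybenzoate
Conditions: H2 (1 atm), 10% Pd/C, EtOAc/EtOH, rt; filtration under argon
Reagents that add atoms: none
Why: Catalytic hydrogenolysis of the two benzyl aryl ethers. The ester C–O bond is to a saturated primary carbon, not a benzylic one, so it is not cleaved, and the saturated chain with its C16 centre is inert.

## Compound list

1 | (S)-2-methylbutan-1-ol | CC[C@H](C)CO | starting material
2 | (S)-1-bromo-2-methylbutane | CC[C@H](C)CBr | intermediate
3 | diethyl malonate (diethyl propanedioate) | CCOC(=O)CC(=O)OCC | starting material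
4 | diethyl 2-[(2S)-2-methylbutyl]propanedioate | CC[C@H](C)CC(C(=O)OCC)C(=O)OCC | intermediate
5 | 2-[(2S)-2-methylbutyl]propanedioic acid | CC[C@H](C)CC(C(=O)O)C(=O)O | intermediate
6 | (S)-4-methylhexanoic acid | CC[C@H](C)CCC(=O)O | intermediate
7 | tetradecanedioic acid | OC(=O)CCCCCCCCCCCCC(=O)O | starting material
8 | dimethyl tetradecanedioate | COC(=O)CCCCCCCCCCCCC(=O)OC | intermediate
9 | barium bis(14-methoxy-14-oxotetradecanoate) | [Ba+2].COC(=O)CCCCCCCCCCCCC(=O)[O-].COC(=O)CCCCCCCCCCCCC(=O)[O-] | intermediate
10 | 14-methoxy-14-oxotetradecanoic acid (monomethyl tetradecanedioate) | COC(=O)CCCCCCCCCCCCC(=O)O | intermediate
11 | methyl (16S)-16-methyloctadecanoate | CC[C@H](C)CCCCCCCCCCCCCCC(=O)OC | intermediate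
12 | (16S)-16-methyloctadecan-1-ol | CC[C@H](C)CCCCCCCCCCCCCCCO | intermediate
13 | 2,3-dihydroxybenzoic acid | O=C(O)c1cccc(O)c1O | starting material
14 | benzyl 2,3-bis(benzyloxy)benzoate | O=C(OCc1ccccc1)c1cccc(OCc2ccccc2)c1OCc1ccccc1 | intermediate
15 | 2,3-bis(benzyloxy)benzoic acid | O=C(O)c1cccc(OCc2ccccc2)c1OCc1ccccc1 | intermediate
16 | (16S)-16-methyloctadecyl 2,3-bis(benzyloxy)benzoate | CC[C@H](C)CCCCCCCCCCCCCCCOC(=O)c1cccc(OCc2ccccc2)c1OCc1ccccc1 | intermediate
17 | Gentiside F, (16S)-16-methyloctadecyl 2,3-dihydroxybenzoate | CC[C@H](C)CCCCCCCCCCCCCCCOC(=O)c1cccc(O)c1O | target

## Step count and least certain steps

Total step count: 11. Longest linear sequence: 7 steps (steps 1, 2, 3, 6, 7, 10, 11). Steps 4–5 and 8–9 are two-step side branches.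

**Step 6 (key step).**
- What may go wrong: the two primary radicals partition statistically, so much of the current goes into symmetrical dimers. Disproportionation and further oxidation to cations would add alkane, alkene and ether by-products. The sparingly soluble long-chain diester may coat the anode and raise the cell voltage. The cross product may be hard to free from esters of similar polarity.
- Fallback: a polar copper-catalysed coupling that moves the bond formation to C14–C15. It sets out from 10 and 2 and returns to the route at 11. The carboxyl group of 10 is reduced chemoselectively with BH3·THF (THF, 0 °C) to methyl 14-hydroxytetradecanoate F1. F1 is converted with CBr4 and PPh3 (CH2Cl2) into methyl 14-bromotetradecanoate F2. Bromide 2 is turned with Mg in THF into (S)-2-methylbutylmagnesium bromide F3. F3 is coupled with F2 under Li2CuCl4 (cat.) in THF/NMP at −20 to 0 °C, a copper-catalysed alkyl–alkyl Grignard coupling that tolerates the ester at low temperature, to give 11.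

**Step 2.**
- What may go wrong: substitution at the β-branched primary bromide is slow, so E2 elimination, loss of the volatile bromide and some dialkylation can compete.
- Fallback: it sets out from 2 and returns at 6, bypassing 4 and 5. Bromide 2 is coupled with allylmagnesium bromide under Li2CuCl4 (cat.) in THF to give (S)-5-methylhept-1-ene F4. Oxidative cleavage of the terminal alkene with RuCl3 (cat.) and NaIO4 in MeCN/EtOAc/H2O then gives 6.

**Step 5.**
- What may go wrong: if the barium salt does not precipitate cleanly, over-hydrolysis to the diacid or incomplete conversion leaves a statistical mixture.
- Fallback: it sets out from 7 and 8 and returns at 10 (F0: no new compound). Equimolar 7 and 8 are heated with catalytic H2SO4 and a little MeOH in di-n-butyl ether at about 130 °C. Acid-catalysed ester interchange equilibrates the mixture towards 10. Half-ester 10 is separated from neutral 8 by base extraction and from poorly soluble 7 by crystallisation, and both are recycled.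

**Step 10.**
- What may go wrong: rearrangement of the O-acylisourea to an unreactive N-acylurea before acyl transfer, and incomplete removal of the urea from the waxy ester.
- Fallback: the polarity is reversed. It sets out from 12 and 15 and returns at 16. Alcohol 12 is converted with CBr4 and PPh3 (CH2Cl2) into (16S)-1-bromo-16-methyloctadecane F5, and the caesium carboxylate of 15 (Cs2CO3, DMF, 50 °C) is O-alkylated with F5 to give 16.

**Step 11.**
- What may go wrong: incomplete cleavage of the more hindered C2 benzyl ether, catalyst deactivation by the chelating catechol, and air oxidation of the product during filtration.
- Fallback: a protecting-group-free esterification. It sets out from 12 and 13 and returns at 17, bypassing 14, 15 and 16 (F0: no new compound). Alcohol 12 and acid 13 are combined with PPh3 and DIAD in THF at 0 °C to rt (Mitsunobu esterification). The carboxylic acid is far more acidic than the phenols and is the pronucleophile that attacks the alkoxyphosphonium ion, so the ester should form without O-alkylation of the catechol.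

## Further compounds

F1 | step 6 | methyl 14-hydroxytetradecanoate | COC(=O)CCCCCCCCCCCCCO
F2 | step 6 | methyl 14-bromotetradecanoate | COC(=O)CCCCCCCCCCCCCBr
F3 | step 6 | (S)-2-methylbutylmagnesium bromide | CC[C@H](C)C[Mg]Br
F4 | step 2 | (S)-5-methylhept-1-ene | CC[C@H](C)CCC=C
F0 | step 5 | none | none
F5 | step 10 | (16S)-1-bromo-16-methyloctadecane | CC[C@H](C)CCCCCCCCCCCCCCCBr
F0 | step 11 | none | none
A1 | alternative 1 | (R)-tert-butyldimethyl{[16-(4,4,5,5-tetramethyl-1,3,2-dioxaborolan-2-yl)heptadecyl]oxy}silane | CC1(C)OB(OC1(C)C)[C@H](C)CCCCCCCCCCCCCCCO[Si](C)(C)C(C)(C)C
A2 | alternative 1 | tert-butyldimethyl{[15-(4,4,5,5-tetramethyl-1,3,2-dioxaborolan-2-yl)pentadecyl]oxy}silane | CC1(C)OB(OC1(C)C)CCCCCCCCCCCCCCCO[Si](C)(C)C(C)(C)C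
A3 | alternative 1 | ethyl 2,4,6-triisopropylbenzoate | CCOC(=O)c1c(C(C)C)cc(C(C)C)cc1C(C)C
A4 | alternative 2 | ethyl (3S,4E)-18-(benzyloxy)-3-methyloctadec-4-enoate | CCOC(=O)C[C@H](C)/C=C/CCCCCCCCCCCCCOCc1ccccc1
A5 | alternative 2 | (2E,4S)-17-(benzyloxy)heptadec-2-en-4-ol | C/C=C/[C@@H](O)CCCCCCCCCCCCCOCc1ccccc1
A6 | alternative 2 | triethyl orthoacetate | CCOC(C)(OCC)OCC
A7 | alternative 3 | (R)-tert-butyldimethyl[(16-methyloctadec-17-en-1-yl)oxy]silane | C=C[C@H](C)CCCCCCCCCCCCCCCO[Si](C)(C)C(C)(C)C
A8 | alternative 3 | (E)-[(18-bromooctadec-16-en-1-yl)oxy](tert-butyl)dimethylsilane | BrC/C=C/CCCCCCCCCCCCCCCO[Si](C)(C)C(C)(C)C
A9 | alternative 3 | methylmagnesium bromide | C[Mg]Br
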